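**Assumption:** the SMILES is read as 5R at the butenolide stereocentre, 2Z at the hydroxymethyl-bearing alkene and 6E at the methyl-bearing alkene of the side chain; methyl 4-hydroxybut-2-ynoate is taken as a catalogue compound.

## Retrosynthetic overview

1. The cyclohexene ring is bought with dihydro-β-ionone; the butenolide is the only ring made, and it is made last.
2. Last disconnection: the lactone O1–C5 bond together with the neighbouring CH2–alkenyl bond, giving a (Z)-alkenyl iodide and (2E)-3-(hydroxymethyl)penta-2,4-dienoic acid. These are joined by an enantioselective palladium-catalysed alkenylative lactonisation in which the C–O bond closes the ring and sets C5.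
3. The (Z)-alkenyl iodide comes from a homoallylic Grignard reagent, propargyl alcohol and iodine by anti-carbomagnesiation, which sets the 2Z alkene.
4. The homoallylic bromide comes from dihydro-β-ionone through a terminal alkyne and methylalumination/oxirane opening, which sets the 6E alkene.
5. The dienoic acid comes from methyl 4-hydroxybut-2-ynoate by hydroiodination, vinyl coupling and saponification.

## Route

**Step 1**
Reactants: 1 dihydro-β-ionone
Product: 3 2-(but-3-yn-1-yl)-1,3,3-trimethylcyclohex-1-ene, via enol diethyl phosphate 2 (not isolated)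
Conditions: LDA (1.1 equiv), THF, −78 °C; ClP(O)(OEt)2, −78 °C → rt; LDA (2.3 equiv), −78 °C → rt; H2O
Reagents that add atoms: none
Why: Kinetic enolisation on the methyl side, O-phosphorylation and double elimination of the enol phosphate with LDA convert the methyl ketone into the terminal alkyne (ketone-to-alkyne conversion via an enol phosphate); no stereocentre is involved.

**Step 2**
Reactants: 3 2-(but-3-yn-1-yl)-1,3,3-trimethylcyclohex-1-ene
Product: 6 (3E)-4-methyl-6-(2,6,6-trimethylcyclohex-1-en-1-yl)hex-3-en-1-ol, via alkenyldimethylalane 4 (not isolated), via lithium alkenylalanate 5 (not isolated)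
Conditions: Me3Al (2 equiv), Cp2ZrCl2 (0.25 equiv), CH2Cl2, rt; n-BuLi, hexane, 0 °C; oxirane, THF, 0 °C → rt; aq. HCl
Reagents that add atoms: trimethylaluminium, C[Al](C)C; oxirane, C1CO1
Why: Zirconium-catalysed syn-methylalumination (Negishi carboalumination) puts the methyl group on the internal carbon cis to aluminium, and the alanate opens oxirane with retention, which fixes the E trisubstituted alkene; the tetrasubstituted ring alkene is inert.

**Step 3**
Reactants: 6 (3E)-4-methyl-6-(2,6,6-trimethylcyclohex-1-en-1-yl)hex-3-en-1-ol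
Product: 7 2-[(3E)-6-bromo-3-methylhex-3-en-1-yl]-1,3,3-trimethylcyclohex-1-ene
Conditions: CBr4, PPh3, CH2Cl2, 0 °C
Reagents that add atoms: carbon tetrabromide, BrC(Br)(Br)Br
Why: Appel bromination of a primary alcohol proceeds under neutral conditions that leave both alkenes and the alkene geometry untouched.

**Step 4**
Reactants: 7 2-[(3E)-6-bromo-3-methylhex-3-en-1-yl]-1,3,3-trimethylcyclohex-1-ene; 9 propargyl alcohol
Product: 11 (2Z)-3-iodo-2-[(3E)-4-methyl-6-(2,6,6-trimethylcyclohex-1-en-1-yl)hex-3-en-1-yl]prop-2-en-1-ol, via homoallylic Grignard reagent 8 (not isolated), via cyclic alkenylmagnesium alkoxide 10 (not isolated)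
Conditions: 7, Mg, Et2O, reflux; 9 + i-PrMgCl (1.0 equiv), THF, 0 °C, then the Grignard solution (1.3 equiv), CuI (10 mol%), rt, 16 h; I2, Et2O, −20 → 0 °C; aq. Na2S2O3
Reagents that add atoms: iodine, II
Why: Copper-catalysed anti-carbomagnesiation of the propargyl alkoxide delivers the alkyl group to C2 and magnesium to C3 cis to the CH2O group in a five-membered chelate, and iodinolysis with retention gives the iodide cis to the hydroxymethyl group (this sets the 2Z alkene of the target).

**Step 5**
Reactants: 12 methyl 4-hydroxybut-2-ynoate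
Product: 13 methyl (2Z)-4-hydroxy-3-iodobut-2-enoate
Conditions: NaI, AcOH, 70 °C
Reagents that add atoms: sodium iodide, [Na+].[I-]
Why: Conjugate anti-hydroiodination of the ynoate places iodine at C3 cis to the ester, so the hydroxymethyl group is trans to the ester and cannot lactonise.

**Step 6**
Reactants: 13 methyl (2Z)-4-hydroxy-3-iodobut-2-enoate
Product: 15 (2E)-3-(hydroxymethyl)penta-2,4-dienoic acid, via methyl dienoate 14 (not isolated)
Conditions: vinylboronic acid pinacol ester, Pd(dppf)Cl2 (3 mol%), K2CO3, THF/H2O, 45 °C; then LiOH, 0 °C → rt; 1 M HCl to pH 3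
Reagents that add atoms: 4,4,5,5-tetramethyl-2-vinyl-1,3,2-dioxaborolane, C=CB1OC(C)(C)C(C)(C)O1; lithium hydroxide, [Li+].[OH-]
Why: Suzuki–Miyaura vinylation with retention of alkene geometry followed by saponification in the same flask gives the acid with the vinyl group cis to the carboxyl group, the arrangement needed for ring closure in step 7.

**Step 7**
Reactants: 11 (2Z)-3-iodo-2-[(3E)-4-methyl-6-(2,6,6-trimethylcyclohex-1-en-1-yl)hex-3-en-1-yl]prop-2-en-1-ol; 15 (2E)-3-(hydroxymethyl)penta-2,4-dienoic acid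
Product: 16 (6Z)-neomanoalide
Conditions: Pd2(dba)3 (2.5 mol%), spirobiindane phosphoramidite Siphos-PE (6 mol%; the antipode that gives 5R is used), Ag2CO3 (0.6 equiv), THF, 35 °C, dark
Reagents that add atoms: none
Why: Proposed new method: zerovalent palladium inserts into the C–I bond of 11 with retention, Ag2CO3 removes iodide and converts 15 into its carboxylate, the cationic alkenylpalladium (divalent palladium) binds the terminal vinyl group of 15, and the carboxylate, held cis to that vinyl group, attacks its internal carbon anti to palladium in a 5-exo acyloxypalladation that forms the O1–C5 bond and the butenolide ring under facial control by the chiral ligand (this C–O bond formation sets C5 as R), after which C(sp3)–C(sp2) reductive elimination joins the terminal CH2 to the alkenyl carbon with its Z geometry intact; the closest known reaction types are the palladium-catalysed enantioselective carboetherification and carboamination of alkenes with alkenyl halides and the coupling–cyclisation of 2,3-allenoic and 4-alkynoic acids with organic halides, none shown for a 2,4-dienoic acid giving a butenolide with a stereocentre at C5.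

## Compound list

1 | dihydro-β-ionone, 4-(2,6,6-trimethylcyclohex-1-en-1-yl)butan-2-one | CC(=O)CCC1=C(C)CCCC1(C)C | starting material
2 | diethyl 4-(2,6,6-trimethylcyclohex-1-en-1-yl)but-1-en-2-yl phosphate | C=C(CCC1=C(C)CCCC1(C)C)OP(=O)(OCC)OCC | intermediate
3 | 2-(but-3-yn-1-yl)-1,3,3-trimethylcyclohex-1-ene | C#CCCC1=C(C)CCCC1(C)C | intermediate
4 | dimethyl[(1E)-2-methyl-4-(2,6,6-trimethylcyclohex-1-en-1-yl)but-1-en-1-yl]alane | C[Al](C)/C=C(\C)CCC1=C(C)CCCC1(C)C | intermediate
5 | lithium butyl(dimethyl)[(1E)-2-methyl-4-(2,6,6-trimethylcyclohex-1-en-1-yl)but-1-en-1-yl]alanate | [Li+].CCCC[Al-](C)(C)/C=C(\C)CCC1=C(C)CCCC1(C)C | intermediate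
6 | (3E)-4-methyl-6-(2,6,6-trimethylcyclohex-1-en-1-yl)hex-3-en-1-ol | OCC/C=C(\C)CCC1=C(C)CCCC1(C)C | intermediate
7 | 2-[(3E)-6-bromo-3-methylhex-3-en-1-yl]-1,3,3-trimethylcyclohex-1-ene | BrCC/C=C(\C)CCC1=C(C)CCCC1(C)C | intermediate
8 | [(3E)-4-methyl-6-(2,6,6-trimethylcyclohex-1-en-1-yl)hex-3-en-1-yl]magnesium bromide | Br[Mg]CC/C=C(\C)CCC1=C(C)CCCC1(C)C | intermediate
9 | propargyl alcohol, prop-2-yn-1-ol | C#CCO | starting material
10 | 4-[(3E)-4-methyl-6-(2,6,6-trimethylcyclohex-1-en-1-yl)hex-3-en-1-yl]-2,5-dihydro-1,2-oxamagnesole (cyclic alkenylmagnesium alkoxide, Mg cis to CH2O) | C1(CC/C=C(\C)CCC2=C(C)CCCC2(C)C)=C[Mg]OC1 | intermediate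
11 | (2Z)-3-iodo-2-[(3E)-4-methyl-6-(2,6,6-trimethylcyclohex-1-en-1-yl)hex-3-en-1-yl]prop-2-en-1-ol | OC/C(CC/C=C(\C)CCC1=C(C)CCCC1(C)C)=C\I | intermediate
12 | methyl 4-hydroxybut-2-ynoate | COC(=O)C#CCO | starting material
13 | methyl (2Z)-4-hydroxy-3-iodobut-2-enoate | COC(=O)/C=C(\I)CO | intermediate
14 | methyl (2E)-3-(hydroxymethyl)penta-2,4-dienoate | COC(=O)/C=C(\C=C)CO | intermediate
15 | (2E)-3-(hydroxymethyl)penta-2,4-dienoic acid | OC(=O)/C=C(\C=C)CO | intermediate
16 | (6Z)-neomanoalide, (5R)-4-(hydroxymethyl)-5-[(2Z,6E)-3-(hydroxymethyl)-7-methyl-9-(2,6,6-trimethylcyclohex-1-en-1-yl)nona-2,6-dien-1-yl]furan-2(5H)-one | CC1=C(CC/C(C)=C/CC/C(=C/C[C@H]2OC(=O)C=C2CO)CO)C(C)(C)CCC1 | target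

## Step count and risks

Total steps: 7 (steps 1–4 for the alkenyl iodide, steps 5–6 for the dienoic acid, step 7 to join them).
Longest linear sequence: 5 steps (1, 2, 3, 4, 7).

**Most likely to fail, 1: step 7 (the proposed new step).** The alkylpalladium or allylpalladium intermediate may lose a β-hydrogen to give a triene instead of closing the lactone, the ligand may give low selectivity, and the base may erode the C5 stereocentre. Fallback by known chemistry, setting out from 11 and 13 and coming back at 16: silylate 11 (TBSCl, imidazole) to tert-butyl({(2Z)-3-iodo-2-[(3E)-4-methyl-6-(2,6,6-trimethylcyclohex-1-en-1-yl)hex-3-en-1-yl]prop-2-en-1-yl}oxy)dimethylsilane F1. Exchange iodine for lithium (t-BuLi, Et2O, −78 °C) and open oxirane (BF3·OEt2) to give the homoallylic alcohol (3Z,7E)-4-({[tert-butyl(dimethyl)silyl]oxy}methyl)-8-methyl-10-(2,6,6-trimethylcyclohex-1-en-1-yl)deca-3,7-dien-1-ol F2. Oxidise with Dess–Martin periodinane (NaHCO3) to the aldehyde (3Z,7E)-4-({[tert-butyl(dimethyl)silyl]oxy}methyl)-8-methyl-10-(2,6,6-trimethylcyclohex-1-en-1-yl)deca-3,7-dienal F3, used at once. Join F3 to iodo ester 13 in a ligand-controlled asymmetric Nozaki–Hiyama–Kishi alkenylation (CrCl2, catalytic NiCl2, chiral oxazoline–sulfonamide ligand, the antipode giving the R carbinol); the chromium alkoxide sits cis to the ester and lactonises on work-up to the mono-silyl ether (5R)-5-[(2Z,6E)-3-({[tert-butyl(dimethyl)silyl]oxy}methyl)-7-methyl-9-(2,6,6-trimethylcyclohex-1-en-1-yl)nona-2,6-dien-1-yl]-4-(hydroxymethyl)furan-2(5H)-one F4. HF·pyridine then gives 16.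

**Most likely to fail, 2: step 6.** The hydroxy dienoic acid is small, polar and polymerisable, and hydroxide may add to the dienoate or attack the iodo enoate. Fallback, setting out from 9 and coming back at 15, with no ester and no saponification: carboxylate the dianion of propargyl alcohol 9 (EtMgBr, 2 equiv, THF; CO2) to 4-hydroxybut-2-ynoic acid F5; hydroiodinate (NaI, AcOH) to (2Z)-4-hydroxy-3-iodobut-2-enoic acid F6; then a base-free Stille vinylation (tributyl(vinyl)stannane, Pd2(dba)3, AsPh3, NMP, rt) gives 15 directly.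

**Most likely to fail, 3: step 4.** Wurtz coupling during Grignard formation and incomplete carbomagnesiation would waste the three-step bromide. Fallback, setting out from 4 and 9 and coming back at 11, attaching the terpenoid chain by an sp3–sp2 coupling instead:
- Iodinate alane 4 (I2, THF, −30 °C) to 2-[(3E)-4-iodo-3-methylbut-3-en-1-yl]-1,3,3-trimethylcyclohex-1-ene F7.
- Add vinylmagnesium bromide to 9 (CuI cat.) and quench the chelate with Me3SiCl (the O-silyl group is cleaved on acidic work-up) to give (2Z)-2-ethenyl-3-(trimethylsilyl)prop-2-en-1-ol F8.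
- Hydroborate the vinyl group with 9-BBN to 9-[(3Z)-3-(hydroxymethyl)-4-(trimethylsilyl)but-3-en-1-yl]-9-borabicyclo[3.3.1]nonane F9 (its hydroxyl is borylated in the flask and freed on work-up).
- Couple F9 with F7 (Pd(dppf)Cl2, aq. K3PO4, B-alkyl Suzuki–Miyaura) to (2Z)-2-[(3E)-4-methyl-6-(2,6,6-trimethylcyclohex-1-en-1-yl)hex-3-en-1-yl]-3-(trimethylsilyl)prop-2-en-1-ol F10.
- Iododesilylation with retention (N-iodosuccinimide, MeCN, 0 °C) gives 11.

## Further compounds

F1 | step 7 | tert-butyl({(2Z)-3-iodo-2-[(3E)-4-methyl-6-(2,6,6-trimethylcyclohex-1-en-1-yl)hex-3-en-1-yl]prop-2-en-1-yl}oxy)dimethylsilane | CC(C)(C)[Si](C)(C)OC/C(CC/C=C(\C)CCC1=C(C)CCCC1(C)C)=C\I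
F2 | step 7 | (3Z,7E)-4-({[tert-butyl(dimethyl)silyl]oxy}methyl)-8-methyl-10-(2,6,6-trimethylcyclohex-1-en-1-yl)deca-3,7-dien-1-ol | CC(C)(C)[Si](C)(C)OC/C(CC/C=C(\C)CCC1=C(C)CCCC1(C)C)=C\CCO
F3 | step 7 | (3Z,7E)-4-({[tert-butyl(dimethyl)silyl]oxy}methyl)-8-methyl-10-(2,6,6-trimethylcyclohex-1-en-1-yl)deca-3,7-dienal | CC(C)(C)[Si](C)(C)OC/C(CC/C=C(\C)CCC1=C(C)CCCC1(C)C)=C\CC=O
F4 | step 7 | (5R)-5-[(2Z,6E)-3-({[tert-butyl(dimethyl)silyl]oxy}methyl)-7-methyl-9-(2,6,6-trimethylcyclohex-1-en-1-yl)nona-2,6-dien-1-yl]-4-(hydroxymethyl)furan-2(5H)-one | CC1=C(CC/C(C)=C/CC/C(=C/C[C@H]2OC(=O)C=C2CO)CO[Si](C)(C)C(C)(C)C)C(C)(C)CCC1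
F5 | step 6 | 4-hydroxybut-2-ynoic acid | OC(=O)C#CCO
F6 | step 6 | (2Z)-4-hydroxy-3-iodobut-2-enoic acid | OC(=O)/C=C(\I)CO
F7 | step 4 | 2-[(3E)-4-iodo-3-methylbut-3-en-1-yl]-1,3,3-trimethylcyclohex-1-ene | I/C=C(\C)CCC1=C(C)CCCC1(C)C
F8 | step 4 | (2Z)-2-ethenyl-3-(trimethylsilyl)prop-2-en-1-ol | OC/C(C=C)=C\[Si](C)(C)C
F9 | step 4 | 9-[(3Z)-3-(hydroxymethyl)-4-(trimethylsilyl)but-3-en-1-yl]-9-borabicyclo[3.3.1]nonane | OC/C(CCB1C2CCCC1CCC2)=C\[Si](C)(C)C
F10 | step 4 | (2Z)-2-[(3E)-4-methyl-6-(2,6,6-trimethylcyclohex-1-en-1-yl)hex-3-en-1-yl]-3-(trimethylsilyl)prop-2-en-1-ol | OC/C(CC/C=C(\C)CCC1=C(C)CCCC1(C)C)=C\[Si](C)(C)C
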